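The numbers were set for the occasion; the run is a simulation.

In a closed, stirred vessel of constant volume, held at one temperature, a starting complex trades leaving ligand for incoming ligand step by step, with two side exits along the way.

the same everywhere: incoming ligand 10.0 mM; capture agent 0.200 mM; time 15 min
- west: starting complex 0.20 mM
- north: starting complex 0.60 mM
- south: starting complex 2.0 mM
- north-east: starting complex 6.0 mM
- north-west: starting complex 20 mM

    starting complex + incoming ligand → leaving ligand + complex with one exchanged (k1 = 2.7 M⁻¹ s⁻¹)
    complex with one exchanged + incoming ligand → leaving ligand + complex with two exchanged (k2 = 18 M⁻¹ s⁻¹)
    complex with two exchanged + incoming ligand → leaving ligand + complex with three exchanged (k3 = 0.46 M⁻¹ s⁻¹)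
    complex with three exchanged + incoming ligand → leaving ligand + complex with four exchanged (k4 = 4.7 M⁻¹ s⁻¹)
    complex with one exchanged → side product (k5 = 0.0061 s⁻¹)
    complex with two exchanged + capture agent → trapped intermediate (k6 = 10 M⁻¹ s⁻¹)

- [complex with three exchanged] at the end for west, north, south, north-east, north-west, in this order
- how the row runs (falls, then rises / hardly changes / rises, then falls / rises all the way / falls all the way)

- "hardly changes" means that all values lie within two and a half points (for a concentration: within two and a half percent of the largest)
- run time (west): 15 min

I follow one molecule of starting complex. It takes one incoming ligand in the first exchange and then stands at a fork as complex with one exchanged. At 10.0 mM of ligand the second exchange behaves as a pseudo-first-order step of 0.180 s⁻¹, while the side product forms at 0.0061 s⁻¹, which is far slower. So the chance p of going on, the faster rate over the sum of the two, is 96.7%, a figure that belongs to the charged ligand and falls as the ligand falls.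

In west the half-life of starting complex by the first step is 0.43 min, and that of complex with two exchanged by the third step is longer, at 2.5 min, so I let the first two exchanges draw on the ligand first. Hence b, one plus p, is 1.97, and I call it the ligand bill, the incoming ligand taken per molecule of starting complex on the way to complex with two exchanged.

Dividing the ligand charge by the bill gives a starting charge of 5.08 mM. South asks for 3.93 mM of ligand, less than the charge, so by this bill 6.07 mM of ligand remains for the third exchange. North-east asks for 11.8 mM, more than the charge, which by this bill makes the ligand the limiting reagent. The fourth exchange has about ten times the constant of the third, so complex with three exchanged is passed on quickly while ligand lasts. I therefore expect the row to rise, then fall, turning near 5.08 mM, and I commit to no figures for its points.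

The forecast gives 1.200 × 10⁻⁴ mM, 0.001 mM, 0.035 mM, 0.29 mM and 0.07 mM, so that the row rises, then falls, holding that at high loading “the ligand runs out and freezes the sequence early”.

The simulation gives 1.47 × 10⁻⁴ mM, 0.00123 mM, 0.0342 mM, 0.266 mM and 0.0791 mM, and the row rises, then falls.

In west the first step had half of its turnover up to 15.0 min behind it by 0.433 min, the second by 0.531 min and the third by 2.67 min, with 93.3% of the ligand still there at the end. In north-east the ligand stood at 0.0423% at 15.0 min, with complex with two exchanged at 56.3% and starting complex at 19.2% of the starting complex charged. The row's turn reads 5.3 mM, against my 5.08 mM. In north-west, with the ligand at 0%, the 10.0 mM of leaving ligand over the 6.12 mM of starting complex consumed comes to 1.63 per molecule, below the bill of 1.97.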